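**Strategy.** The route rests on cutting both bonds at C8 of the directly attached coumarin (coumarin B): C8–C6 to the cyclohexene and, next to it, C7–OCH3. In the target, C8 lies between the lactone oxygen O1 (on C8a) and the C7 methoxy group, and cyclohexene C6 is allylic to the C4=C5 alkene. Adding the oxygen of a tertiary allylic methyl ether at C4 to a coumarin 7,8-aryne, followed by a [3,3] shift, should therefore install in one operation the C8–C6 bond, the C6 stereocentre, the C4=C5 alkene and the C7 methoxy group. The precursors are an o-silylaryl triflate of 5-methoxycoumarin and an enantiopure cis-4-methoxy-1,4-dimethylcyclohexenyl TIPS-alkyne.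

Key step: step 12

**Remarks on the chemistry**
- Numbering: cyclohexene atoms keep the target numbers throughout. C1 is the quaternary carbon (CH3 and the two-carbon bridge), C2 and C3 are CH2, C4 carries the second CH3, C5 is the ring CH next to it, and C6 is the aryl-bearing CH. Coumarin atoms carry their usual numbers. Coumarin A sits on the bridge; coumarin B is bonded to C6.
- Assumption: the (S)-proline-derived oxazaborolidinium salt of step 1 is taken to give (S)-3. The sense is to be checked on 3 by optical rotation, and the enantiomeric catalyst is used if it proves opposite.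
- Assumption: 7-hydroxy-5-methoxycoumarin (15) is taken as purchasable.
- Naming: in the product of the key step (23) the aryl-bearing ring carbon is a CH, and methyl and alkynyl share the quaternary carbon. It is therefore a 3,6-dimethyl-6-(silylethynyl)cyclohex-2-en-1-yl coumarin.
- Descriptor changes at C1 along the route (for example S in 27, R in 28) reflect priority changes only; no bond at C1 is touched after step 1.

**Route**

Step 1
Reactants: 1 isoprene; 2 methacrolein
Product: 3 (1S)-1,4-dimethylcyclohex-3-ene-1-carbaldehyde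
Conditions: (S)-3,3-diphenyl-1-(2-methylphenyl)tetrahydro-1H,3H-pyrrolo[1,2-c][1,3,2]oxazaborole·HNTf2 (10 mol %), CH2Cl2, −78 °C
Reagents that add atoms: none
Why: Enantioselective Lewis-acid-catalysed Diels–Alder reaction in which the boron-bound s-trans enal is shielded on one face by a catalyst aryl group, the 2-substituted diene adds with "para" regiochemistry, and the facial bias sets the quaternary stereocentre C1.

Step 2
Reactants: 3 (1S)-1,4-dimethylcyclohex-3-ene-1-carbaldehyde
Product: 4 [(1S)-1,4-dimethylcyclohex-3-en-1-yl]methanol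
Conditions: NaBH4, MeOH, 0 °C
Reagents that add atoms: none
Why: Hydride reduction of the aldehyde to the primary alcohol (NaBH4 reduction) leaves the isolated alkene and the quaternary centre untouched and provides the directing hydroxyl for step 3.

Step 3
Reactants: 4 [(1S)-1,4-dimethylcyclohex-3-en-1-yl]methanol
Product: 5 [(1S,3S,6R)-3,6-dimethyl-7-oxabicyclo[4.1.0]heptan-3-yl]methanol (epoxide oxygen cis to CH2OH)
Conditions: VO(acac)2 (3 mol %), t-BuOOH (decane), CH2Cl2, 0 °C → rt
Reagents that add atoms: tert-butyl hydroperoxide, CC(C)(C)OO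
Why: Hydroxyl-directed epoxidation, in which the vanadium alkoxide of the pseudo-axial CH2OH group delivers the peroxide oxygen to the alkene face on which it sits, so that the new C4 and C5 centres carry the epoxide oxygen cis to CH2OH.

Step 4
Reactants: 5 [(1S,3S,6R)-3,6-dimethyl-7-oxabicyclo[4.1.0]heptan-3-yl]methanol
Product: 6 (1S,3S,6R)-3,6-dimethyl-7-oxabicyclo[4.1.0]heptane-3-carbaldehyde
Conditions: Pr4N[RuO4] (5 mol %), N-methylmorpholine N-oxide, 4 Å MS, CH2Cl2, rt
Reagents that add atoms: none
Why: Catalytic perruthenate (Ley–Griffith) oxidation of a primary alcohol to the aldehyde under neutral conditions that should spare the trisubstituted epoxide, and the quaternary α-carbon cannot epimerise.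

Step 5
Reactants: 6 (1S,3S,6R)-3,6-dimethyl-7-oxabicyclo[4.1.0]heptane-3-carbaldehyde
Product: 7 (1R,4S,6S)-4-ethynyl-1,4-dimethyl-7-oxabicyclo[4.1.0]heptane
Conditions: dimethyl (1-diazo-2-oxopropyl)phosphonate, K2CO3, MeOH, 0 °C → rt
Reagents that add atoms: dimethyl (1-diazo-2-oxopropyl)phosphonate, COP(=O)(OC)C(=[N+]=[N-])C(C)=O
Why: Ohira–Bestmann homologation, in which methanolysis of the reagent releases the diazomethylphosphonate anion that converts the non-enolisable aldehyde into the terminal alkyne through the alkylidene carbene, under conditions too mild to open the epoxide.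

Step 6
Reactants: 7 (1R,4S,6S)-4-ethynyl-1,4-dimethyl-7-oxabicyclo[4.1.0]heptane
Product: 9 {[(1S,3S,6R)-3,6-dimethyl-7-oxabicyclo[4.1.0]heptan-3-yl]ethynyl}tri(propan-2-yl)silane, via lithium acetylide 8 (not isolated)
Conditions: n-BuLi, THF, −78 °C; i-Pr3SiCl, −78 °C → rt
Reagents that add atoms: chlorotri(propan-2-yl)silane, CC(C)[Si](Cl)(C(C)C)C(C)C
Why: Deprotonation of the terminal alkyne and C-silylation of the lithium acetylide, with the silyl chloride chosen over the triflate so that no Lewis acid able to open the epoxide is present.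

Step 7
Reactants: 9 {[(1S,3S,6R)-3,6-dimethyl-7-oxabicyclo[4.1.0]heptan-3-yl]ethynyl}tri(propan-2-yl)silane
Product: 12 (1R,4S)-1,4-dimethyl-4-{[tri(propan-2-yl)silyl]ethynyl}cyclohex-2-en-1-ol, via hydroxy selenide 10 (not isolated), via selenoxide 11 (not isolated)
Conditions: (PhSe)2, NaBH4, EtOH, reflux; then THF, 30% H2O2, 0 °C → rt
Reagents that add atoms: none
Why: Epoxide-to-allylic-alcohol transposition by selenide opening and selenoxide syn-elimination, in which PhSe− attacks the secondary carbon C5 by SN2 so that the C4–O bond and its configuration are untouched, and the selenoxide can only eliminate toward C6 because C4 bears no hydrogen, giving the C5=C6 alkene and the tertiary alcohol cis to the alkynyl group.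

Step 8
Reactants: 12 (1R,4S)-1,4-dimethyl-4-{[tri(propan-2-yl)silyl]ethynyl}cyclohex-2-en-1-ol
Product: 14 {[(1S,4R)-4-methoxy-1,4-dimethylcyclohex-2-en-1-yl]ethynyl}tri(propan-2-yl)silane (methoxy cis to alkynyl), via sodium alkoxide 13 (not isolated)
Conditions: NaH, THF–DMF, 0 °C; MeI, rt
Reagents that add atoms: iodomethane, CI
Why: Williamson etherification of the tertiary alkoxide with iodomethane breaks no bond at C4, so the configuration is retained, and the silylalkyne is inert to NaH.

Step 9
Reactants: 15 7-hydroxy-5-methoxycoumarin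
Product: 16 7-hydroxy-8-iodo-5-methoxy-2H-chromen-2-one
Conditions: I2, KI, 20% aq. NH3, rt; then dil. HCl
Reagents that add atoms: iodine, II
Why: Electrophilic aromatic iodination of the phenoxide, expected at C8 as for 7-hydroxycoumarins in general, since C8 is ortho to O7, para to the 5-methoxy group, less hindered than C6 and favoured by bond fixation.

Step 10
Reactants: 16 7-hydroxy-8-iodo-5-methoxy-2H-chromen-2-one
Product: 17 8-iodo-5-methoxy-7-[(trimethylsilyl)oxy]-2H-chromen-2-one
Conditions: (Me3Si)2NH, THF, 65 °C; evaporation, used crude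
Reagents that add atoms: hexamethyldisilazane, C[Si](C)(C)N[Si](C)(C)C
Why: O-Silylation of the acidic phenol with hexamethyldisilazane gives the silyl ether with ammonia as the only by-product and needs no aqueous work-up.

Step 11
Reactants: 17 8-iodo-5-methoxy-7-[(trimethylsilyl)oxy]-2H-chromen-2-one
Product: 20 5-methoxy-2-oxo-8-(trimethylsilyl)-2H-chromen-7-yl trifluoromethanesulfonate, via aryllithium 18 (not isolated), via lithium phenoxide 19 (not isolated)
Conditions: n-BuLi (1.05 equiv), THF, −100 °C → −78 °C; Tf2O, −78 → 0 °C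
Reagents that add atoms: trifluoromethanesulfonic anhydride, O=S(=O)(OS(=O)(=O)C(F)(F)F)C(F)(F)F
Why: Iodine–lithium exchange, retro-Brook (1,3 O-to-C) silyl migration and O-triflation, where the iodide is chosen because exchange at −100 °C should outrun addition of n-BuLi to the lactone, the ortho-silyloxy group traps the aryllithium intramolecularly, and the stabilised 7-oxidocoumarin is then triflated.

Step 12
Reactants: 14 {[(1S,4R)-4-methoxy-1,4-dimethylcyclohex-2-en-1-yl]ethynyl}tri(propan-2-yl)silane; 20 5-methoxy-2-oxo-8-(trimethylsilyl)-2H-chromen-7-yl trifluoromethanesulfonate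
Product: 23 8-[(1R,6S)-3,6-dimethyl-6-{[tri(propan-2-yl)silyl]ethynyl}cyclohex-2-en-1-yl]-5,7-dimethoxy-2H-chromen-2-one (aryl cis to alkynyl), via aryne 21 (not isolated), via zwitterion 22 (not isolated)
Conditions: CsF (6 equiv), PhMe–MeCN (3:1), 14 at 1 M, 20 (3 equiv) added in portions, 25 → 40 °C
Reagents that add atoms: none
Why: Proposed new method: fluoride removes the trimethylsilyl group of 20 and triflate departs to give aryne 21, whose C7 is the electrophilic terminus because the inductively withdrawing ring oxygen O1 on C8a stabilises charge at the adjacent C8, so the ether oxygen of 14 adds at C7 and an in-plane aryl anion develops at C8 (zwitterion 22). The anion then attacks the allyl terminus C6 through the six-membered array C8–C7–O–C4–C5=C6 while the activated O–C4 bond breaks, an anion-accelerated [3,3] shift (formally an intramolecular SN2′) that forms C8–C6, moves the alkene to C4=C5 and leaves the methyl group on the C7 oxygen. The closest known reactions are the aryne aza-Claisen rearrangement of tertiary allylamines, its sulfur counterpart with allyl sulfides, and the thermal Claisen rearrangement of coumarin 7-allyl ethers to C8; an allylic ether as the σ-nucleophile is the untested element. No ring is closed. The new stereocentre C6 is controlled by the C4 ether centre, because the shift is suprafacial on the allyl unit and the oxygen at C4 is cis to the alkynyl group, so the aryl group arrives on that face, past the slim alkyne and not the methyl group of C1. The step needs site selectivity on the aryne (secured by O1 next to C8), attack at C6 over C4 (a six- against a four-membered transition state, and C4 is fully substituted) and rearrangement over loss of the allyl unit as a diene, which is countered by an ether-free medium of low acidity, a high concentration of 14 and slow release of the aryne from an excess of 20.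

Step 13
Reactants: 23 8-[(1R,6S)-3,6-dimethyl-6-{[tri(propan-2-yl)silyl]ethynyl}cyclohex-2-en-1-yl]-5,7-dimethoxy-2H-chromen-2-one
Product: 24 8-[(1R,6S)-6-ethynyl-3,6-dimethylcyclohex-2-en-1-yl]-5,7-dimethoxy-2H-chromen-2-one
Conditions: Bu4NF, THF, 0 °C
Reagents that add atoms: none
Why: Fluoride-mediated protodesilylation of the C(sp)–Si bond, with brief exposure at 0 °C expected to leave the lactone and both stereocentres unaffected.

Step 14
Reactants: 25 5,7-dimethoxycoumarin
Product: 26 8-iodo-5,7-dimethoxy-2H-chromen-2-one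
Conditions: N-iodosuccinimide, CF3CO2H (cat.), MeCN, rt
Reagents that add atoms: N-iodosuccinimide, O=C1CCC(=O)N1I
Why: Acid-activated electrophilic aromatic iodination of the electron-rich ring, expected at C8, which is activated ortho by the 7-methoxy and para by the 5-methoxy group and is less hindered than C6 between two methoxy groups.

Step 15
Reactants: 24 8-[(1R,6S)-6-ethynyl-3,6-dimethylcyclohex-2-en-1-yl]-5,7-dimethoxy-2H-chromen-2-one; 26 8-iodo-5,7-dimethoxy-2H-chromen-2-one
Product: 27 8-{[(1S,2R)-2-(5,7-dimethoxy-2-oxo-2H-chromen-8-yl)-1,4-dimethylcyclohex-3-en-1-yl]ethynyl}-5,7-dimethoxy-2H-chromen-2-one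
Conditions: Pd(PPh3)2Cl2 (5 mol %), CuI (10 mol %), Et3N, DMF, 60 °C, degassed
Reagents that add atoms: none
Why: Sonogashira coupling, in which oxidative addition of the aryl iodide to zerovalent palladium, transmetalation from the copper acetylide and reductive elimination form the C(sp2)–C(sp) bond without touching either stereocentre.

Step 16
Reactants: 27 8-{[(1S,2R)-2-(5,7-dimethoxy-2-oxo-2H-chromen-8-yl)-1,4-dimethylcyclohex-3-en-1-yl]ethynyl}-5,7-dimethoxy-2H-chromen-2-one
Product: 28 8-[(Z)-2-[(1R,2R)-2-(5,7-dimethoxy-2-oxo-2H-chromen-8-yl)-1,4-dimethylcyclohex-3-en-1-yl]ethenyl]-5,7-dimethoxy-2H-chromen-2-one (CNP0164660.3)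
Conditions: H2 (1 atm), Pd/CaCO3 poisoned with Pb(OAc)2, quinoline, EtOAc, rt
Reagents that add atoms: none
Why: Cis-semihydrogenation, in which syn delivery of one equivalent of H2 on the lead-poisoned palladium surface gives the Z-alkene, while the trisubstituted ring alkene and the two coumarin C3=C4 bonds should not be reduced.

**Compound list**

1 | isoprene (2-methylbuta-1,3-diene) | C=CC(C)=C | starting material
2 | methacrolein (2-methylprop-2-enal) | CC(=C)C=O | starting material
3 | (1S)-1,4-dimethylcyclohex-3-ene-1-carbaldehyde | O=C[C@@]1(C)CCC(C)=CC1 | intermediate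
4 | [(1S)-1,4-dimethylcyclohex-3-en-1-yl]methanol | OC[C@@]1(C)CCC(C)=CC1 | intermediate
5 | [(1S,3S,6R)-3,6-dimethyl-7-oxabicyclo[4.1.0]heptan-3-yl]methanol (epoxide O cis to CH2OH) | OC[C@@]1(C)CC[C@@]2(C)O[C@H]2C1 | intermediate
6 | (1S,3S,6R)-3,6-dimethyl-7-oxabicyclo[4.1.0]heptane-3-carbaldehyde | O=C[C@@]1(C)CC[C@@]2(C)O[C@H]2C1 | intermediate
7 | (1R,4S,6S)-4-ethynyl-1,4-dimethyl-7-oxabicyclo[4.1.0]heptane | C#C[C@@]1(C)CC[C@@]2(C)O[C@H]2C1 | intermediate
8 | lithium [(1S,3S,6R)-3,6-dimethyl-7-oxabicyclo[4.1.0]heptan-3-yl]ethynide | [Li]C#C[C@@]1(C)CC[C@@]2(C)O[C@H]2C1 | intermediate (not isolated)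
9 | {[(1S,3S,6R)-3,6-dimethyl-7-oxabicyclo[4.1.0]heptan-3-yl]ethynyl}tri(propan-2-yl)silane | CC(C)[Si](C(C)C)(C(C)C)C#C[C@@]1(C)CC[C@@]2(C)O[C@H]2C1 | intermediate
10 | (1R,2R,4S)-1,4-dimethyl-2-(phenylselanyl)-4-{[tri(propan-2-yl)silyl]ethynyl}cyclohexan-1-ol (Se trans to OH) | CC(C)[Si](C(C)C)(C(C)C)C#C[C@@]1(C)CC[C@@](C)(O)[C@H]([Se]c2ccccc2)C1 | intermediate (not isolated)
11 | Se-oxide of 10, (1R,2R,4S)-1,4-dimethyl-2-(phenylseleninyl)-4-{[tri(propan-2-yl)silyl]ethynyl}cyclohexan-1-ol (mixture at Se) | CC(C)[Si](C(C)C)(C(C)C)C#C[C@@]1(C)CC[C@@](C)(O)[C@H]([Se](=O)c2ccccc2)C1 | intermediate (not isolated)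
12 | (1R,4S)-1,4-dimethyl-4-{[tri(propan-2-yl)silyl]ethynyl}cyclohex-2-en-1-ol (OH cis to alkynyl) | CC(C)[Si](C(C)C)(C(C)C)C#C[C@@]1(C)CC[C@@](C)(O)C=C1 | intermediate
13 | sodium (1R,4S)-1,4-dimethyl-4-{[tri(propan-2-yl)silyl]ethynyl}cyclohex-2-en-1-olate | CC(C)[Si](C(C)C)(C(C)C)C#C[C@@]1(C)CC[C@@](C)([O-])C=C1.[Na+] | intermediate (not isolated)
14 | {[(1S,4R)-4-methoxy-1,4-dimethylcyclohex-2-en-1-yl]ethynyl}tri(propan-2-yl)silane (OMe cis to alkynyl) | CC(C)[Si](C(C)C)(C(C)C)C#C[C@@]1(C)CC[C@@](C)(OC)C=C1 | intermediate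
15 | 7-hydroxy-5-methoxycoumarin | COc1cc(O)cc2oc(=O)ccc12 | starting material
16 | 7-hydroxy-8-iodo-5-methoxy-2H-chromen-2-one | COc1cc(O)c(I)c2oc(=O)ccc12 | intermediate
17 | 8-iodo-5-methoxy-7-[(trimethylsilyl)oxy]-2H-chromen-2-one | COc1cc(O[Si](C)(C)C)c(I)c2oc(=O)ccc12 | intermediate
18 | {5-methoxy-2-oxo-7-[(trimethylsilyl)oxy]-2H-chromen-8-yl}lithium | COc1cc(O[Si](C)(C)C)c([Li])c2oc(=O)ccc12 | intermediate (not isolated)
19 | lithium 5-methoxy-2-oxo-8-(trimethylsilyl)-2H-chromen-7-olate | COc1cc([O-])c([Si](C)(C)C)c2oc(=O)ccc12.[Li+] | intermediate (not isolated)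
20 | 5-methoxy-2-oxo-8-(trimethylsilyl)-2H-chromen-7-yl trifluoromethanesulfonate | COc1cc(OS(=O)(=O)C(F)(F)F)c([Si](C)(C)C)c2oc(=O)ccc12 | intermediate
21 | 7,8-didehydro-5-methoxy-2H-chromen-2-one (5-methoxycoumarin-7,8-yne) | COC1=CC#CC2=C1C=CC(=O)O2 | intermediate (not isolated)
22 | [(1R,4S)-1,4-dimethyl-4-{[tri(propan-2-yl)silyl]ethynyl}cyclohex-2-en-1-yl](methyl)(5-methoxy-2-oxo-2H-chromen-8-id-7-yl)oxonium (zwitterion) | CC(C)[Si](C(C)C)(C(C)C)C#C[C@@]1(C)CC[C@@](C)([O+](C)C2=[C-]C3=C(C=CC(=O)O3)C(OC)=C2)C=C1 | intermediate (not isolated)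
23 | 8-[(1R,6S)-3,6-dimethyl-6-{[tri(propan-2-yl)silyl]ethynyl}cyclohex-2-en-1-yl]-5,7-dimethoxy-2H-chromen-2-one | CC(C)[Si](C(C)C)(C(C)C)C#C[C@@]1(C)CCC(C)=C[C@H]1c1c(OC)cc(OC)c2ccc(=O)oc12 | intermediate
24 | 8-[(1R,6S)-6-ethynyl-3,6-dimethylcyclohex-2-en-1-yl]-5,7-dimethoxy-2H-chromen-2-one | C#C[C@@]1(C)CCC(C)=C[C@H]1c1c(OC)cc(OC)c2ccc(=O)oc12 | intermediate
25 | 5,7-dimethoxycoumarin | COc1cc(OC)c2ccc(=O)oc2c1 | starting material
26 | 8-iodo-5,7-dimethoxy-2H-chromen-2-one | COc1cc(OC)c2ccc(=O)oc2c1I | intermediate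
27 | 8-{[(1S,2R)-2-(5,7-dimethoxy-2-oxo-2H-chromen-8-yl)-1,4-dimethylcyclohex-3-en-1-yl]ethynyl}-5,7-dimethoxy-2H-chromen-2-one | COc1cc(OC)c2ccc(=O)oc2c1C#C[C@@]1(C)CCC(C)=C[C@H]1c1c(OC)cc(OC)c2ccc(=O)oc12 | intermediate
28 | 8-[(Z)-2-[(1R,2R)-2-(5,7-dimethoxy-2-oxo-2H-chromen-8-yl)-1,4-dimethylcyclohex-3-en-1-yl]ethenyl]-5,7-dimethoxy-2H-chromen-2-one | COc1cc(OC)c2ccc(=O)oc2c1/C=C\[C@@]1(C)CCC(C)=C[C@H]1c1c(OC)cc(OC)c2ccc(=O)oc12 | target

**Step count**

Total: 16 steps. Longest linear sequence: 12 steps (steps 1–8, 12, 13, 15, 16); steps 9–11 and step 14 are side branches.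

**Steps most likely to fail**

1. Step 12. The hindered ether oxygen may be outcompeted by self-reaction of the aryne or by an ene reaction at the ring alkene. The O-arylated oxonium ion may also shed the cyclohexenyl group, by proton transfer to the aryl anion or by ionisation, instead of rearranging. The fallback uses known chemistry only; it sets out from alcohol 12 (with phenol 15) and returns at 23. Alcohol 12 would be converted with n-BuLi and ClCO2Me into methyl (1R,4S)-1,4-dimethyl-4-{[tri(propan-2-yl)silyl]ethynyl}cyclohex-2-en-1-yl carbonate F1. Tsuji–Trost etherification of F1 with 15 (Pd2(dba)3, PPh3, THF) should give the tertiary aryl ether 7-{[(1R,4S)-1,4-dimethyl-4-{[tri(propan-2-yl)silyl]ethynyl}cyclohex-2-en-1-yl]oxy}-5-methoxy-2H-chromen-2-one F2. Net retention at C4 is expected from double inversion, and attack at the more substituted allyl terminus follows the known formation of 1,1-dimethylallyl aryl ethers. Heating F2 in N,N-diethylaniline should effect the aromatic Claisen rearrangement to C8, the usual site for 7-allyloxycoumarins, suprafacially, to give 8-[(1R,6S)-3,6-dimethyl-6-{[tri(propan-2-yl)silyl]ethynyl}cyclohex-2-en-1-yl]-7-hydroxy-5-methoxy-2H-chromen-2-one F3. Methylation of F3 (MeI, K2CO3, acetone) then gives 23.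

2. Step 11. Addition of n-BuLi to the lactone carbonyl or to C4 may compete with iodine–lithium exchange, or the aryllithium may be protonated before the silyl group migrates. The fallback keeps organolithium reagents away from the lactone; it sets out from 16 and returns at 20. Phenol 16 would be protected (4-methoxybenzyl chloride, K2CO3, DMF) as 8-iodo-5-methoxy-7-[(4-methoxyphenyl)methoxy]-2H-chromen-2-one F4. Palladium-catalysed silylation of F4 with Me3SiSiMe3 (Pd2(dba)3, 2-(di-tert-butylphosphino)biphenyl, LiOAc, DMF, 100 °C) should give 5-methoxy-7-[(4-methoxyphenyl)methoxy]-8-(trimethylsilyl)-2H-chromen-2-one F5. Oxidative removal of the benzyl group (DDQ, CH2Cl2–pH 7 buffer) avoids acid, which would protodesilylate, and gives 7-hydroxy-5-methoxy-8-(trimethylsilyl)-2H-chromen-2-one F6. Triflation of F6 (Tf2O, pyridine, CH2Cl2, 0 °C) gives 20.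

3. Step 3. Facial selectivity may be poor because the directing hydroxyl is three bonds from the alkene, which would erode the cis relationship between the C4 oxygen and the C1 substituent on which the key step depends. The fallback enforces that relationship with a lactone bridge; it sets out from 3 and returns at 12 in the same number of steps. Pinnick oxidation of 3 (NaClO2, NaH2PO4, 2-methylbut-2-ene, t-BuOH–H2O) gives (1S)-1,4-dimethylcyclohex-3-ene-1-carboxylic acid F7. Selenolactonisation (PhSeCl, CH2Cl2, −78 °C) should open the seleniranium ion at the tertiary C4 (Markovnikov) and can only bridge cis, giving (1R,4S,6R)-1,4-dimethyl-6-(phenylselanyl)-2-oxabicyclo[2.2.2]octan-3-one F8. Selenoxide syn-elimination (H2O2, THF, 0 °C → rt) can only run toward C6 and gives (1R,4S)-1,4-dimethyl-2-oxabicyclo[2.2.2]oct-5-en-3-one F9. Reduction with i-Bu2AlH (CH2Cl2, −78 °C) gives the lactol (1R,4S)-1,4-dimethyl-2-oxabicyclo[2.2.2]oct-5-en-3-ol F10. Ohira–Bestmann homologation of its open hydroxy-aldehyde form gives (1R,4S)-4-ethynyl-1,4-dimethylcyclohex-2-en-1-ol F11. Double deprotonation (n-BuLi, 2.1 equiv) and C-silylation with i-Pr3SiCl give 12.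

Further compounds
F1 | step 12 | methyl (1R,4S)-1,4-dimethyl-4-{[tri(propan-2-yl)silyl]ethynyl}cyclohex-2-en-1-yl carbonate | CC(C)[Si](C(C)C)(C(C)C)C#C[C@@]1(C)CC[C@@](C)(OC(=O)OC)C=C1
F2 | step 12 | 7-{[(1R,4S)-1,4-dimethyl-4-{[tri(propan-2-yl)silyl]ethynyl}cyclohex-2-en-1-yl]oxy}-5-methoxy-2H-chromen-2-one | CC(C)[Si](C(C)C)(C(C)C)C#C[C@@]1(C)CC[C@@](C)(Oc2cc(OC)c3ccc(=O)oc3c2)C=C1
F3 | step 12 | 8-[(1R,6S)-3,6-dimethyl-6-{[tri(propan-2-yl)silyl]ethynyl}cyclohex-2-en-1-yl]-7-hydroxy-5-methoxy-2H-chromen-2-one | CC(C)[Si](C(C)C)(C(C)C)C#C[C@@]1(C)CCC(C)=C[C@H]1c1c(O)cc(OC)c2ccc(=O)oc12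
F4 | step 11 | 8-iodo-5-methoxy-7-[(4-methoxyphenyl)methoxy]-2H-chromen-2-one | COc1ccc(COc2cc(OC)c3ccc(=O)oc3c2I)cc1
F5 | step 11 | 5-methoxy-7-[(4-methoxyphenyl)methoxy]-8-(trimethylsilyl)-2H-chromen-2-one | COc1ccc(COc2cc(OC)c3ccc(=O)oc3c2[Si](C)(C)C)cc1
F6 | step 11 | 7-hydroxy-5-methoxy-8-(trimethylsilyl)-2H-chromen-2-one | COc1cc(O)c([Si](C)(C)C)c2oc(=O)ccc12
F7 | step 3 | (1S)-1,4-dimethylcyclohex-3-ene-1-carboxylic acid | OC(=O)[C@@]1(C)CCC(C)=CC1
F8 | step 3 | (1R,4S,6R)-1,4-dimethyl-6-(phenylselanyl)-2-oxabicyclo[2.2.2]octan-3-one | O=C1O[C@]2(C)CC[C@@]1(C)C[C@H]2[Se]c1ccccc1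
F9 | step 3 | (1R,4S)-1,4-dimethyl-2-oxabicyclo[2.2.2]oct-5-en-3-one | O=C1O[C@]2(C)CC[C@@]1(C)C=C2
F10 | step 3 | (1R,4S)-1,4-dimethyl-2-oxabicyclo[2.2.2]oct-5-en-3-ol (lactol, anomer mixture) | OC1O[C@]2(C)CC[C@@]1(C)C=C2
F11 | step 3 | (1R,4S)-4-ethynyl-1,4-dimethylcyclohex-2-en-1-ol | C#C[C@@]1(C)CC[C@@](C)(O)C=C1
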